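**Retrosynthetic overview**

1. Numbering of the carbocycle: C1 (CH bearing ring B), C2 (CH–CH3), C3 (=C–CH3), C4 (=CH), C4a/C8a (fusion to ring A). C4 is the one unsubstituted ring carbon between ring A (C4a) and C3, so removing it leaves a cis-3-aryl-2-methylindan-1-one whose carbonyl carbon is C3. Forward, a one-carbon insertion with aryl shift forms C3–C4 and C4–C4a and turns the five-membered ring into the six-membered one.
2. After the expansion the C3 ketone lies next to benzylic C4H2: enol triflate (C3=C4), methyl cross-coupling, desilylation.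
3. The indanone must carry its carbonyl on the ring-A carbon next to the free aromatic CH (C5) and its aryl-bearing carbon on the ring-A carbon next to C8–OMe. Ring A is therefore taken as a syringyl ketone and the five-membered ring is closed at its ortho carbon (Nazarov); acylative closure of a syringylpropanoic acid would give the 5,6,7-trioxygenated isomer.
4. C1 is set by Rh/(S)-BINAP conjugate arylation of the 2-methylindenone with the ring-B boronic acid. C2 is set by kinetic protonation of the enolate anti to the aryl group (cis).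
5. Ring order: ring A (bought), five-membered ring (Nazarov), ring B attached, six-membered carbocycle by ring expansion. Both phenols travel as TIPS ethers, because hydrogenolysis of benzyl ethers would endanger the C3=C4 styrene.

Key step: step 9

Remark: C1–C8a above are the target locants; systematic names of intermediates use their own locants. ArB = 3,5-dimethoxy-4-(triisopropylsilyloxy)phenyl.
Assumption: ketone 1 (propiosyringone) is bought.
Assumption: the facial sense of step 7 is assigned by analogy with 2-cyclopentenone under Rh/(S)-BINAP; if the benzo-fused enone reverses it, (R)-BINAP is used.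

**Route**

Step 1
Reactants: 1 1-(4-hydroxy-3,5-dimethoxyphenyl)propan-1-one
Product: 2 1-(4-hydroxy-3,5-dimethoxyphenyl)-2-methylprop-2-en-1-one
Conditions: (CH2O)n, i-Pr2NH·TFA, TFA (cat.), THF, reflux; used crude
Reagents that add atoms: formaldehyde (as paraformaldehyde), C=O
Why: Mannich-type α-methylenation (aldol–elimination with formaldehyde mediated by the ammonium salt) of an aryl ethyl ketone; both positions ortho to the phenol carry OMe, so the ring cannot be aminomethylated, and no stereocentre is formed.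

Step 2
Reactants: 2 1-(4-hydroxy-3,5-dimethoxyphenyl)-2-methylprop-2-en-1-one
Product: 3 5-hydroxy-4,6-dimethoxy-2-methylindan-1-one (racemic)
Conditions: TfOH, ClCH2CH2Cl, 0 → 50 °C
Reagents that add atoms: none
Why: Nazarov-type 4π-electrocyclisation of the O-protonated aryl vinyl ketone closes the five-membered ring at the ring carbon ortho to the carbonyl, which is ortho and para to the two methoxy groups; this puts the carbonyl next to the free aromatic CH and the CH2 next to C4–OMe, and the racemic C2 centre is removed in step 4.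

Step 3
Reactants: 3 5-hydroxy-4,6-dimethoxy-2-methylindan-1-one
Product: 4 4,6-dimethoxy-2-methyl-5-(triisopropylsilyloxy)indan-1-one (racemic)
Conditions: TIPSCl, imidazole, DMF, rt → 40 °C
Reagents that add atoms: chlorotriisopropylsilane, CC(C)[Si](Cl)(C(C)C)C(C)C
Why: Standard silylation of an acidic phenol; the TIPS ether should survive amide bases, BF3 at low temperature and palladium, and is cleaved at the end by fluoride without touching the styrene.

Step 4
Reactants: 4 4,6-dimethoxy-2-methyl-5-(triisopropylsilyloxy)indan-1-one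
Product: 6 4,6-dimethoxy-2-methyl-5-(triisopropylsilyloxy)-1H-inden-1-one, via trimethylsilyl enol ether 5 (not isolated)
Conditions: LDA, TMSCl, THF, −78 °C; then Pd(OAc)2 (10 mol %), O2 (1 atm), DMSO, rt
Reagents that add atoms: none
Why: Saegusa–Ito dehydrogenation in its aerobic catalytic form: the silyl enol ether gives a Pd(II) enolate and β-hydride elimination of the benzylic C3–H gives the endocyclic enone, which the 2-methyl group stabilises against dimerisation; the racemic C2 centre disappears.

Step 5
Reactants: 7 4-bromo-2,6-dimethoxyphenol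
Product: 8 (4-bromo-2,6-dimethoxyphenoxy)triisopropylsilane
Conditions: TIPSCl, imidazole, DMF, rt → 40 °C
Reagents that add atoms: chlorotriisopropylsilane, CC(C)[Si](Cl)(C(C)C)C(C)C
Why: Same phenol silylation as in step 3, here on the ring-B building block.

Step 6
Reactants: 8 (4-bromo-2,6-dimethoxyphenoxy)triisopropylsilane
Product: 10 [3,5-dimethoxy-4-(triisopropylsilyloxy)phenyl]boronic acid, via aryllithium 9 (not isolated)
Conditions: n-BuLi, THF, −78 °C; B(Oi-Pr)3, −78 °C → rt; 1 M HCl
Reagents that add atoms: triisopropyl borate, CC(C)OB(OC(C)C)OC(C)C; water, O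
Why: Bromine–lithium exchange, borate trapping and hydrolysis (standard arylboronic acid synthesis); the silyloxy group is para to lithium, so no silyl migration is expected.

Step 7
Reactants: 6 4,6-dimethoxy-2-methyl-5-(triisopropylsilyloxy)-1H-inden-1-one; 10 [3,5-dimethoxy-4-(triisopropylsilyloxy)phenyl]boronic acid
Product: 11 (3S)-3-ArB-4,6-dimethoxy-2-methyl-5-(triisopropylsilyloxy)indan-1-one (C2 epimer mixture)
Conditions: [Rh(OH)((S)-binap)]2 (3 mol %), dioxane/H2O 10:1, 40–60 °C
Reagents that add atoms: none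
Why: Hayashi–Miyaura rhodium-catalysed asymmetric 1,4-addition: the aryl–Rh(I)/(S)-BINAP species inserts the strained indenone C2=C3 bond and delivers ring B to one face of C3 (3S, catalyst control), while hydrolysis of the oxa-π-allyl rhodium leaves C2 uncontrolled, which step 8 corrects.

Step 8
Reactants: 11 (3S)-3-ArB-4,6-dimethoxy-2-methyl-5-(triisopropylsilyloxy)indan-1-one
Product: 13 (2S,3S)-3-ArB-4,6-dimethoxy-2-methyl-5-(triisopropylsilyloxy)indan-1-one (cis), via lithium enolate 12 (not isolated)
Conditions: LDA, THF, −78 °C; t-BuCO2H, THF, −78 °C; cold pH 7 buffer; used at once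
Reagents that add atoms: none
Why: Kinetic protonation of the planar lithium enolate: the bulky acid delivers the proton to C2 from the face opposite the C3 aryl group, so the methyl group ends cis to the aryl group (2S); this contra-thermodynamic isomer is kept cold and not chromatographed on basic media.

Step 9
Reactants: 13 (2S,3S)-3-ArB-4,6-dimethoxy-2-methyl-5-(triisopropylsilyloxy)indan-1-one; 14 trimethylsilyldiazomethane
Product: 16 (3S,4S)-4-ArB-5,7-dimethoxy-3-methyl-6-(triisopropylsilyloxy)-3,4-dihydronaphthalen-2(1H)-one (cis), via α-trimethylsilyl ketone 15 (not isolated)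
Conditions: 14 (2 equiv), BF3·OEt2 (1.5 equiv), CH2Cl2, −78 → −40 °C; then 1 M HCl, THF, 0 °C
Reagents that add atoms: none
Why: BF3 activates the C1 carbonyl of 13 (C3 of the target), the diazo carbon of 14 adds, and loss of N2 from the betaine is coupled to a 1,2-shift of the ring-A carbon C7a (C4a of the target), which forms C3–C4 and C4–C4a and gives the α-silyl ketone 15 that is protodesilylated on acidic work-up. The closest known reaction is the Lewis-acid-promoted diazoalkane (Tiffeneau–Demjanov-type) homologation of 1-indanones to 2-tetralones. The six-membered carbocycle arises by ring expansion of the five-membered ring through this 1,2-shift, not by a cyclisation. No stereocentre is created in 16 (the transient C–Si centre is lost on desilylation), and C3 and C4 of 16 are spectators. The step needs aryl rather than C2-alkyl migration, which π-participation of the electron-rich ring (para-silyloxy donor) and the preference of the bulky Me3Si/N2 unit to avoid the α-methyl side should secure, and single insertion, which the silyl group secures by masking the product as α-silyl ketone or enol silane. The cis C2 configuration should be retained because the conditions are cold and free of base.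

Step 10
Reactants: 16 (3S,4S)-4-ArB-5,7-dimethoxy-3-methyl-6-(triisopropylsilyloxy)-3,4-dihydronaphthalen-2(1H)-one
Product: 18 (3S,4S)-4-ArB-5,7-dimethoxy-3-methyl-6-(triisopropylsilyloxy)-3,4-dihydronaphthalen-2-yl trifluoromethanesulfonate, via potassium enolate 17 (not isolated)
Conditions: KHMDS, THF, −78 °C (ketone added to base); PhNTf2, −78 → 0 °C
Reagents that add atoms: N-phenylbis(trifluoromethanesulfonimide), O=S(=O)(N(c1ccccc1)S(=O)(=O)C(F)(F)F)C(F)(F)F
Why: Kinetic deprotonation of the 2-tetralone at the benzylic C1H2 (more acidic, conjugated and far less hindered than the tertiary C3–H) followed by O-triflation fixes the double bond at C3=C4 of the target; the two stereocentres are not involved.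

Step 11
Reactants: 18 (3S,4S)-4-ArB-5,7-dimethoxy-3-methyl-6-(triisopropylsilyloxy)-3,4-dihydronaphthalen-2-yl trifluoromethanesulfonate
Product: 19 (1S,2S)-1-ArB-6,8-dimethoxy-2,3-dimethyl-7-(triisopropylsilyloxy)-1,2-dihydronaphthalene
Conditions: MeZnCl, Pd(PPh3)4 (5 mol %), THF, rt → 40 °C
Reagents that add atoms: methylzinc chloride, C[Zn]Cl
Why: Negishi cross-coupling of the alkenyl triflate (oxidative addition, transmetalation, reductive elimination) installs the C3 methyl group with the double bond held at C3=C4; neither stereocentre is touched.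

Step 12
Reactants: 19 (1S,2S)-1-ArB-6,8-dimethoxy-2,3-dimethyl-7-(triisopropylsilyloxy)-1,2-dihydronaphthalene
Product: 20 (1S,2S)-1-(4-hydroxy-3,5-dimethoxyphenyl)-6,8-dimethoxy-2,3-dimethyl-1,2-dihydronaphthalen-7-ol (target)
Conditions: TBAF, AcOH, THF, 0 °C, degassed
Reagents that add atoms: none
Why: Fluoride cleavage of both aryl silyl ethers, buffered with acetic acid and run without oxygen, so that the electron-rich phenoxides and the C3=C4 styrene are neither oxidised nor isomerised; the stereocentres are untouched.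

**Compound list**

1 | 1-(4-hydroxy-3,5-dimethoxyphenyl)propan-1-one (propiosyringone) | CCC(=O)c1cc(OC)c(O)c(OC)c1 | starting material
2 | 1-(4-hydroxy-3,5-dimethoxyphenyl)-2-methylprop-2-en-1-one | C=C(C)C(=O)c1cc(OC)c(O)c(OC)c1 | intermediate
3 | 5-hydroxy-4,6-dimethoxy-2-methylindan-1-one (racemic) | CC1Cc2c(OC)c(O)c(OC)cc2C1=O | intermediate
4 | 4,6-dimethoxy-2-methyl-5-(triisopropylsilyloxy)indan-1-one (racemic) | CC1Cc2c(OC)c(O[Si](C(C)C)(C(C)C)C(C)C)c(OC)cc2C1=O | intermediate
5 | trimethylsilyl enol ether of 4 (1-trimethylsilyloxy-2-methyl-3H-indene) | CC1=C(O[Si](C)(C)C)c2cc(OC)c(O[Si](C(C)C)(C(C)C)C(C)C)c(OC)c2C1 | intermediate (not isolated)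
6 | 4,6-dimethoxy-2-methyl-5-(triisopropylsilyloxy)-1H-inden-1-one | CC1=Cc2c(OC)c(O[Si](C(C)C)(C(C)C)C(C)C)c(OC)cc2C1=O | intermediate
7 | 4-bromo-2,6-dimethoxyphenol | COc1cc(Br)cc(OC)c1O | starting material
8 | (4-bromo-2,6-dimethoxyphenoxy)triisopropylsilane | COc1cc(Br)cc(OC)c1O[Si](C(C)C)(C(C)C)C(C)C | intermediate
9 | [3,5-dimethoxy-4-(triisopropylsilyloxy)phenyl]lithium | [Li]c1cc(OC)c(O[Si](C(C)C)(C(C)C)C(C)C)c(OC)c1 | intermediate (not isolated)
10 | [3,5-dimethoxy-4-(triisopropylsilyloxy)phenyl]boronic acid | COc1cc(B(O)O)cc(OC)c1O[Si](C(C)C)(C(C)C)C(C)C | intermediate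
11 | (3S)-3-ArB-4,6-dimethoxy-2-methyl-5-(triisopropylsilyloxy)indan-1-one (C2 epimer mixture) | COc1cc([C@H]2c3c(cc(OC)c(O[Si](C(C)C)(C(C)C)C(C)C)c3OC)C(=O)C2C)cc(OC)c1O[Si](C(C)C)(C(C)C)C(C)C | intermediate
12 | lithium enolate of 11 (C1=C2, 3R) | COc1cc([C@H]2c3c(cc(OC)c(O[Si](C(C)C)(C(C)C)C(C)C)c3OC)C(O[Li])=C2C)cc(OC)c1O[Si](C(C)C)(C(C)C)C(C)C | intermediate (not isolated)
13 | (2S,3S)-3-ArB-4,6-dimethoxy-2-methyl-5-(triisopropylsilyloxy)indan-1-one (cis) | COc1cc([C@H]2c3c(cc(OC)c(O[Si](C(C)C)(C(C)C)C(C)C)c3OC)C(=O)[C@H]2C)cc(OC)c1O[Si](C(C)C)(C(C)C)C(C)C | intermediate (key-step precursor)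
14 | trimethylsilyldiazomethane | C[Si](C)(C)C=[N+]=[N-] | starting material
15 | (3S,4S)-4-ArB-5,7-dimethoxy-3-methyl-6-(triisopropylsilyloxy)-1-(trimethylsilyl)-3,4-dihydronaphthalen-2(1H)-one (C1 epimers) | COc1cc([C@H]2c3c(cc(OC)c(O[Si](C(C)C)(C(C)C)C(C)C)c3OC)C([Si](C)(C)C)C(=O)[C@H]2C)cc(OC)c1O[Si](C(C)C)(C(C)C)C(C)C | intermediate (not isolated)
16 | (3S,4S)-4-ArB-5,7-dimethoxy-3-methyl-6-(triisopropylsilyloxy)-3,4-dihydronaphthalen-2(1H)-one (cis) | COc1cc([C@H]2c3c(cc(OC)c(O[Si](C(C)C)(C(C)C)C(C)C)c3OC)CC(=O)[C@H]2C)cc(OC)c1O[Si](C(C)C)(C(C)C)C(C)C | intermediate (key-step product)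
17 | potassium enolate of 16 (C1=C2 of the tetralone) | COc1cc([C@H]2c3c(cc(OC)c(O[Si](C(C)C)(C(C)C)C(C)C)c3OC)C=C([O-])[C@H]2C)cc(OC)c1O[Si](C(C)C)(C(C)C)C(C)C.[K+] | intermediate (not isolated)
18 | (3S,4S)-4-ArB-5,7-dimethoxy-3-methyl-6-(triisopropylsilyloxy)-3,4-dihydronaphthalen-2-yl trifluoromethanesulfonate | COc1cc([C@H]2c3c(cc(OC)c(O[Si](C(C)C)(C(C)C)C(C)C)c3OC)C=C(OS(=O)(=O)C(F)(F)F)[C@H]2C)cc(OC)c1O[Si](C(C)C)(C(C)C)C(C)C | intermediate
19 | (1S,2S)-1-ArB-6,8-dimethoxy-2,3-dimethyl-7-(triisopropylsilyloxy)-1,2-dihydronaphthalene | COc1cc([C@H]2c3c(cc(OC)c(O[Si](C(C)C)(C(C)C)C(C)C)c3OC)C=C(C)[C@H]2C)cc(OC)c1O[Si](C(C)C)(C(C)C)C(C)C | intermediate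
20 | (1S,2S)-1-(4-hydroxy-3,5-dimethoxyphenyl)-6,8-dimethoxy-2,3-dimethyl-1,2-dihydronaphthalen-7-ol | COc1cc([C@H]2c3c(cc(OC)c(O)c3OC)C=C(C)[C@H]2C)cc(OC)c1O | target

**Step count**

Total: 12 steps. Longest linear sequence: 10 steps (1, 2, 3, 4, 7, 8, 9, 10, 11, 12).

**Steps most likely to fail**

Step 9 (ring expansion). The alkyl carbon C2 may shift in competition with the aryl carbon, addition to the deactivated, hindered aryl ketone may be slow, and the Lewis acid may epimerise C2 before insertion. The fallback sets out from 13 and returns at 16. Non-basic Tebbe methylenation of 13 (THF, −40 → 0 °C) should give the cis exocyclic alkene (2S,3S)-3-ArB-4,6-dimethoxy-2-methyl-1-methylidene-5-(triisopropylsilyloxy)indane F1. Oxidative rearrangement of F1 with PhI(OH)OTs in MeOH/H2O 95:5 at rt should then give 16, because the iodine(III) adduct can only collapse by aryl shift through a phenonium ion.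

Step 7 (asymmetric arylation). Insertion may be slow because of the α-methyl group and the peri methoxy group, facial discrimination may be insufficient, and the electron-rich boronic acid may protodeboronate. The fallback sets out from 1 and returns at 11.
- Acid-mediated condensation of 1 with commercial syringaldehyde (HCl, EtOH) should give the α-methylchalcone (E)-1,3-bis(4-hydroxy-3,5-dimethoxyphenyl)-2-methylprop-2-en-1-one F2.
- Nazarov cyclisation of F2 in hot TFA should give racemic trans-5-hydroxy-3-(4-hydroxy-3,5-dimethoxyphenyl)-4,6-dimethoxy-2-methylindan-1-one F3.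
- Silylation of both phenols (TIPSCl, imidazole, DMF) gives racemic 3-ArB-4,6-dimethoxy-2-methyl-5-(triisopropylsilyloxy)indan-1-one F4.
- Kinetic resolution of F4 by Noyori-type asymmetric transfer hydrogenation (Ru–TsDPEN catalyst, HCO2H/Et3N, rt, about half conversion) uses the catalyst antipode that reduces the 3R ketone to the indanol (3R)-3-ArB-4,6-dimethoxy-2-methyl-5-(triisopropylsilyloxy)indan-1-ol F5. The unreacted 3S ketone is 11.

Step 8 (kinetic protonation). Facial selectivity of proton delivery may be incomplete, and the cis ketone may drift back toward trans during work-up. The fallback sets out from 11 and returns at 13. The enolate is trapped (LDA, TMSCl, THF, −78 °C) and isolated as the silyl enol ether (3R)-3-ArB-4,6-dimethoxy-2-methyl-5-(triisopropylsilyloxy)-1-(trimethylsilyloxy)-3H-indene F6. F6 is then protonated with a Lewis-acid-assisted chiral Brønsted acid (BINOL·SnCl4, toluene, −78 °C), using the BINOL antipode whose preference matches the substrate bias, so that reagent and substrate control both place the proton anti to the aryl group under strictly non-equilibrating conditions.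

**Further compounds**

F1 | step 9 | (2S,3S)-3-ArB-4,6-dimethoxy-2-methyl-1-methylidene-5-(triisopropylsilyloxy)indane | COc1cc([C@H]2c3c(cc(OC)c(O[Si](C(C)C)(C(C)C)C(C)C)c3OC)C(=C)[C@H]2C)cc(OC)c1O[Si](C(C)C)(C(C)C)C(C)C
F2 | step 7 | (E)-1,3-bis(4-hydroxy-3,5-dimethoxyphenyl)-2-methylprop-2-en-1-one | COc1cc(/C=C(\C)C(=O)c2cc(OC)c(O)c(OC)c2)cc(OC)c1O
F3 | step 7 | racemic trans-5-hydroxy-3-(4-hydroxy-3,5-dimethoxyphenyl)-4,6-dimethoxy-2-methylindan-1-one | COc1cc(C2c3c(cc(OC)c(O)c3OC)C(=O)C2C)cc(OC)c1O
F4 | step 7 | racemic 3-ArB-4,6-dimethoxy-2-methyl-5-(triisopropylsilyloxy)indan-1-one | COc1cc(C2c3c(cc(OC)c(O[Si](C(C)C)(C(C)C)C(C)C)c3OC)C(=O)C2C)cc(OC)c1O[Si](C(C)C)(C(C)C)C(C)C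
F5 | step 7 | (3R)-3-ArB-4,6-dimethoxy-2-methyl-5-(triisopropylsilyloxy)indan-1-ol | COc1cc([C@@H]2c3c(cc(OC)c(O[Si](C(C)C)(C(C)C)C(C)C)c3OC)C(O)C2C)cc(OC)c1O[Si](C(C)C)(C(C)C)C(C)C
F6 | step 8 | (3R)-3-ArB-4,6-dimethoxy-2-methyl-5-(triisopropylsilyloxy)-1-(trimethylsilyloxy)-3H-indene | COc1cc([C@H]2c3c(cc(OC)c(O[Si](C(C)C)(C(C)C)C(C)C)c3OC)C(O[Si](C)(C)C)=C2C)cc(OC)c1O[Si](C(C)C)(C(C)C)C(C)C
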